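## The problem

Atoms are numbered by their position in the SMILES string of the target 38 (C1 to C27, O6 on C5, O11 on C10). The rings are A (C3, C4, C5, C7, C9), B (C2, C3, C9, C10, C12, C25, C26, C27), C (C12, C14, C15, C16, C24, C25) and D (C16, C18, C19, C20, C23, C24), and β means the face of the C17 methyl group. Compound 38 is a 5-8-6-6 sesterterpenoid diol: a trans-decalin (rings C and D) is trans-fused through C12–C25 to a cyclooctene (ring B), whose tetrasubstituted C2=C3 alkene is exocyclic to a cyclopentanol (ring A) that shares C3 and C9 with it. Eight stereocentres must be set: C16 and C24 at the C/D fusion, C25 and the quaternary C12 at the B/C fusion (C13 and C17 methyls axial on opposite faces), the C10 carbinol between C12 and C9, and C5, C7 and C9 on ring A, where the C7 methyl is trans to the C5 hydroxyl but cis to the C9–C10 bond. Control can be relayed outward from ring D: C16 and C24 fix the chair of ring C, which directs C25 (attack anti to the C17 methyl) and C12 (axial attack); C12 can direct C10 through a Felkin–Anh transition state; C10 and C5 together can direct C7 and C9. C5 is too remote from the decalin to be controlled by it and is best taken from a building block of known configuration. The cis C7/C9 arrangement is the less stable one and is lost by enolization whenever C3 is a ketone; the tetrasubstituted alkene migrates under acid; the hindered C10 carbinol is a retro-aldol candidate once a C3 ketone is present. Ring B is an eight-membered ring closed through a tetrasubstituted alkene, which rules out ordinary olefin metathesis. The feature that invites a cycloaddition is ring D: the quaternary C16 (C17 methyl, C15) sits next to C24 (H, C25) with the C20 gem-dimethyl group para to C16, the pattern of an adduct of isoprene (C18, C19, C20, C23) with an (E)-2-methyl enal (C15, C16, C24, C25) after one methyl group is added to C20.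

## Retrosynthesis

**C2=C3 (ring B).** Target 38 is the desilylation product of 37, and 37 is cut at the alkene to diketone 36 (C3 cyclopentanone, C2 methyl ketone) for a McMurry coupling. Both alkene carbons come from carbonyls, so the position and the ring-enforced geometry of the alkene are unambiguous. A C26–C27 alkylation would need activating groups that must later be removed. A C9–C10 closure with an allyl metal would bond at C2 and give a six-membered ring. Metathesis does not deliver a tetrasubstituted cyclooctene. The precursor has lost ring B. The forward step must close an eight-membered ring without enolizing the C3 ketone.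

**C7–H and C9–H.** Diketone 36 comes from ketal 35, which is the silyl ether of diol 34, and 34 is the syn-hydrogenation product of cyclopentene diol 33 across C7=C9. The cis C7/C9 relation is contra-thermodynamic, so enolate-based constructions of ring A (conjugate addition then aldol on a 4-silyloxycyclopentenone) would give the C9 epimer. Addition of H2 from the face of the C5 hydroxyl sets both centres at once, and the C10 hydroxyl directs to the same face. The precursor has two stereocentres fewer. The forward step needs a catalyst that reduces a tetrasubstituted alkene under hydroxyl direction.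

**C9–C10.** Diol 33 comes from silyl ether 32, which comes from ketone 31 by reduction; 31 is the oxidation product of carbinol 30, which is cut at C9–C10 into aldehyde 22 and vinyl bromide 28 (through vinyllithium 29). This is the most convergent cut: 19 skeletal carbons in 22 and six in 28. A Felkin–Anh analysis at C12 (C25 anti to the nucleophile, which passes over the C13 methyl) predicts that adding C9 to the aldehyde gives the C10 epimer, whereas adding hydride to the C10 ketone gives the required configuration. The oxidation–reduction pair 30 → 31 → 32 is therefore planned from the start.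

**Ring A piece.** Bromide 28 is the ketal of bromo enone 27 (from enone 25 through dibromide 26), and 25 comes from commercially available (R)-silyloxy enone 23 through silyl enol ether 24. The C5 stereocentre is bought. The methyl group enters by conjugate addition and the alkene is restored by dehydrogenation.

**Decalin end groups.** Aldehyde 22 comes from alcohol 21 and benzyl ether 20. The second C20 methyl of 20 is added to alkene 18 by hydromethylation (through hydrazide 19), and 18 is ketone 16 without its C15 carbonyl (through hydrazone 17). The hydromethylation is placed here because 18 has no other alkene and no group that the radical conditions would touch.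

**C12 quaternary centre.** Ketone 16 is cut at C12–C13 to enone 15 and a methyl cuprate. Enone 15 comes from tertiary alcohol 14 by oxidative transposition, and 14 comes from dienone 11 and (benzyloxymethyl)lithium 13, made from stannane 12. Axial attack on ring C puts the incoming group on the α face, and the target has the methyl axial and C10 equatorial, so C10 must be in place first and the methyl must come last. Methylating a C12 aldehyde enolate would be expected to give the other epimer.

**C25–C26.** Dienone 11 is the α′-alkylation product of dienone 8 with iodide 10 (from bromide 9). The enone blocks the C14 side, so only C25 can be deprotonated, and the C17 methyl shields the β face.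

**Ring C.** Dienone 8 is the aldol condensation product of keto aldehyde 7, the hydrolysis product of ketal 6. The aldehyde is not enolizable, so only C14 can attack C15.

**Ring D (key cut).** Aldehyde 6 is cut at C16–C18 and C23–C24 into enal 4 and isoprene 5. This removes ring D and both of its stereocentres in one step, sets the absolute configuration by catalysis at the third step, and fixes the trans C/D fusion through the alkene geometry of 4.

**Dienophile.** Enal 4 comes from aldehyde 2 and ylide 3 by Wittig reaction; 2 comes from ester 1.

## Roads not taken

**Alternative 1:** Ring B would be closed at C26–C27 by allylic alkylation. Zerovalent palladium (Pd(PPh3)4) ionizes a tertiary allylic carbonate at C3 to a π-allyl complex over C3–C2–C27, and a bis(phenylsulfonyl) carbanion at C26 attacks C27 to give A1 with the alkene at C2=C3.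
- Merits: the closure is catalytic, nearly neutral and runs at low temperature. C3 is not a ketone while the ring closes, so C9 cannot epimerize in that step; in this respect it is gentler than the reductive coupling chosen here.
- Weak points: the carbanion can also reach the C3 terminus, which closes a six-membered ring (C26, C25, C12, C10, C9, C3) through an easier transition state. The cyclooctene needs the less favoured π-allyl geometry. Two sulfonyl groups must be installed at C26 and removed reductively afterwards. The carbonate still has to be made from a C3 ketone with the same epimerizable C9.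
- Comparison: this road solves only ring B and needs the decalin and ring A from elsewhere. The chosen plan sets against it an alkene whose position cannot be in doubt and no activating groups to remove.

**Alternative 2:** Rings A and B would come from a Prins–pinacol reaction. SnCl4 ionizes a C5 dibenzyl acetal, C7 of a (Z)-propenyl group on C10 attacks the oxocarbenium ion (C5–C7), and alkenyl carbon C3 migrates from C10 to C9 (C3–C9). This closes ring A, enlarges a seven-membered ring to ring B and gives ketone A2.
- Merits: two C–C bonds, two rings and the C7/C9 relation (from the Z geometry) in one step. In step count for rings A and B this road is better than the chosen plan, which needs nine steps from 22 and 28.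
- Weak points: A2 is the C5 epimer, so debenzylation and inversion at a hindered cyclopentanol next to the C7 methyl must follow. The substrate (a seven-membered ring with a tetrasubstituted alkene and a tertiary C10 carbinol beside quaternary C12) is itself hard to make. A strong Lewis acid acts next to an acid-labile alkene. Alkyl migration from C12 can compete. The C10 ketone must be reduced in the finished ring system, where the facial preference is unknown.
- Comparison: the chosen plan sets against it a C5 centre of correct configuration from the start, acyclic Felkin–Anh control at C10, and no cationic chemistry after the alkene exists.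

**Alternative 3:** Ring C would be forged by anodic coupling. Constant-current oxidation (reticulated vitreous carbon anode, LiClO4, methanol/dichloromethane, 2,6-lutidine) turns a C10=C12 enol ether into a radical cation whose C12 is attacked by C25 of an allylsilane, giving acetal A3.
- Merits: the C12 quaternary centre, C25 and ring C form in one step. C10 arrives at the aldehyde oxidation level and C25 carries a vinyl handle. This is shorter than the six steps (6 to 10 and 12) that the chosen plan spends on C25 and C12.
- Weak points: the configurations at C12 and C25 relative to C16 and C24 depend on transition-state conformations that the substrate does not secure. The vinyl group supplies only C26 and C27. Nothing in this step sets absolute configuration, so ring D still needs an enantioselective entry.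
- Comparison: this road could even be combined with the cycloaddition used here. The chosen plan sets against it two ring-controlled events of predictable sense: alkylation anti to the angular methyl and axial cuprate addition.

Key step: step 3

Assumption: the sense of induction in step 3 is taken from the usual pre-transition-state model for this catalyst class with α-substituted enals (formyl C–H···O contact, s-trans enal stacked on an aryl group), which assigns (1R,6S)-6 to the (S)-prolinol-derived catalyst; the equally accessible (R)-catalyst would be used if the first run showed the opposite sense.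

## Steps

Step 1
Reactants: 1 ethyl 2-(2-methyl-1,3-dioxolan-2-yl)acetate
Product: 2 2-(2-methyl-1,3-dioxolan-2-yl)acetaldehyde
Conditions: i-Bu2AlH, CH2Cl2, −78 °C; aq. potassium sodium tartrate work-up
Reagents that add atoms: none
Why: Partial reduction of an ester with i-Bu2AlH at low temperature stops at the aluminium hemiacetal, which releases the aldehyde on work-up; the ketal is inert to hydride.

Step 2
Reactants: 2 2-(2-methyl-1,3-dioxolan-2-yl)acetaldehyde; 3 2-(triphenylphosphoranylidene)propanal
Product: 4 (E)-2-methyl-4-(2-methyl-1,3-dioxolan-2-yl)but-2-enal
Conditions: toluene, 80 °C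
Reagents that add atoms: none
Why: Wittig reaction of a stabilized formyl ylide with an aliphatic aldehyde gives the (E)-trisubstituted enal; the ylide does not react with its own product at a useful rate.

Step 3
Reactants: 4 (E)-2-methyl-4-(2-methyl-1,3-dioxolan-2-yl)but-2-enal; 5 isoprene
Product: 6 (1R,6S)-1,4-dimethyl-6-[(2-methyl-1,3-dioxolan-2-yl)methyl]cyclohex-3-ene-1-carbaldehyde
Conditions: (S)-B-(o-tolyl)oxazaborolidine from (S)-α,α-diphenylprolinol and tri(o-tolyl)boroxine (20 mol %), HNTf2 (18 mol %), 5 (5 equiv), CH2Cl2, −78 → −40 °C
Reagents that add atoms: none
Why: The N-protonated oxazaborolidine is a strong chiral Lewis acid that binds the formyl oxygen of 4 and holds the s-trans enal over an aryl group through a formyl C–H···O contact; isoprene then adds in a concerted, asynchronous [4+2] cycloaddition, the closest known reaction type being the cationic oxazaborolidine-catalysed Diels–Alder reaction of α-substituted enals with simple 1,3-dienes. Ring D is closed by the intermolecular cycloaddition itself, with C16–C18 and C23–C24 forming suprafacially on both partners. C16 is set by the catalyst, which leaves one enantioface of the dienophile open (see the assumption), and C24 is set relative to C16 by the E geometry of 4, so that C15 and the C25 arm end up trans on the new ring. The step needs facial and regiochemical selectivity: the face comes from the catalyst and the para orientation (C20 methyl 1,4 to C16) from the larger HOMO coefficient at C1 of isoprene meeting the β-carbon C24. There is no endo/exo question because the diene termini are unsubstituted. A slight deficit of HNTf2 relative to the oxazaborolidine keeps free acid away from the dioxolane.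

Step 4
Reactants: 6 (1R,6S)-1,4-dimethyl-6-[(2-methyl-1,3-dioxolan-2-yl)methyl]cyclohex-3-ene-1-carbaldehyde
Product: 8 trans-fused dienone of rings C and D (C12 ketone; C14=C15; C19=C20; C17 methyl β; H24 α), via keto aldehyde 7 (not isolated)
Conditions: 1 M HCl, THF, 23 °C; then KOH, MeOH, 23 → 50 °C
Reagents that add atoms: water, O
Why: Acid hydrolysis of the dioxolane frees the methyl ketone, and base-mediated intramolecular aldol condensation follows; the aldehyde has no α-hydrogen, so only the C14 enolate can attack C15, closing the six-membered ring C; C16 and C24 are not enolizable.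

Step 5
Reactants: 9 2-(2-bromoethyl)-2-methyl-1,3-dioxolane
Product: 10 2-(2-iodoethyl)-2-methyl-1,3-dioxolane
Conditions: NaI, acetone, reflux
Reagents that add atoms: sodium iodide, [Na+].[I-]
Why: Finkelstein exchange driven by precipitation of NaBr; the iodide is needed because the hindered enolate of step 6 reacts poorly with the bromide.

Step 6
Reactants: 8 trans-fused dienone of rings C and D; 10 2-(2-iodoethyl)-2-methyl-1,3-dioxolane
Product: 11 C25-alkylated dienone (8 with a 2-(2-methyl-1,3-dioxolan-2-yl)ethyl group at C25 on the α face)
Conditions: LiN(i-Pr)2, THF, −78 °C; then 10, HMPA, −78 → −20 °C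
Reagents that add atoms: none
Why: Kinetic α′-deprotonation of an enone gives the cross-conjugated dienolate (C25 is the only acidic position), which is alkylated by SN2 reaction; the C17 methyl shields the β face, so C26 enters α, and this equatorial epimer is also the one favoured on equilibration.

Step 7
Reactants: 11 C25-alkylated dienone; 12 tributyl[(benzyloxy)methyl]stannane
Product: 14 tertiary allylic alcohol (C12 carbinol carrying CH2OBn; both C12 epimers), via (benzyloxymethyl)lithium 13 (not isolated)
Conditions: n-BuLi, THF, −78 °C; then 11, −78 °C
Reagents that add atoms: none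
Why: Tin–lithium exchange gives the α-alkoxy organolithium, which adds 1,2 to the enone carbonyl at low temperature; the configuration at C12 is irrelevant because this centre becomes sp2 in step 8.

Step 8
Reactants: 14 tertiary allylic alcohol
Product: 15 transposed enone (C15 ketone; C14=C12 with CH2OBn on C12)
Conditions: pyridinium chlorochromate (C5H5NH[CrO3Cl]), NaOAc, 4 Å molecular sieves, CH2Cl2, 23 °C
Reagents that add atoms: pyridinium chlorochromate, [O-][Cr](=O)(=O)Cl.c1cc[nH+]cc1
Why: Oxidative 1,3-transposition (Babler–Dauben oxidation): the tertiary chromate ester undergoes a [3,3]-shift to the secondary allylic chromate at C15, which is oxidized to the enone; NaOAc buffers the medium for the dioxolane.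

Step 9
Reactants: 15 transposed enone
Product: 16 β-methyl ketone (C15 ketone; quaternary C12 with α-axial methyl C13 and β-equatorial CH2OBn)
Conditions: Me2CuLi (from MeLi and CuI), BF3·OEt2, Et2O, −78 → −20 °C
Reagents that add atoms: lithium dimethylcuprate, [Li+].C[Cu-]C
Why: Lewis-acid-assisted cuprate conjugate addition to a β,β-disubstituted cyclohexenone; stereoelectronically controlled axial attack on the trans-fused ring comes from the α face (leading directly to the chair enolate), so the methyl becomes axial and the C10 substituent equatorial, as in the target.

Step 10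
Reactants: 16 β-methyl ketone
Product: 18 deoxygenated benzyl ether (ring C saturated; C19=C20 retained), via hydrazone 17 (not isolated)
Conditions: N2H4·H2O, KOH, diethylene glycol, 130 → 200 °C
Reagents that add atoms: none
Why: Wolff–Kishner reduction (Huang–Minlon procedure) removes the C15 carbonyl; the benzyl ether, dioxolane and trisubstituted alkene are stable to hot base and no stereocentre is α to the ketone.

Step 11
Reactants: 18 deoxygenated benzyl ether
Product: 20 gem-dimethyl benzyl ether (ring D saturated; C20 carries C21 and C22), via sulfonyl hydrazide 19 (not isolated)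
Conditions: Fe(acac)3, PhSiH3, CH2=N–NHSO2(n-C8H17) (from paraformaldehyde and the sulfonyl hydrazide), THF/MeOH, 23 °C; then MeOH, 60 °C
Reagents that add atoms: formaldehyde N-(octylsulfonyl)hydrazone, C=NNS(=O)(=O)CCCCCCCC
Why: Mukaiyama-type hydrogen-atom-transfer hydromethylation: Markovnikov hydrogen-atom transfer to C19 gives the tertiary C20 radical, which adds to the formaldehyde hydrazone; the adduct loses sulfinate and N2 on warming in methanol to leave a methyl group; C20 is not stereogenic and 18 has no other alkene.

Step 12
Reactants: 20 gem-dimethyl benzyl ether
Product: 21 primary alcohol (C10–OH)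
Conditions: H2 (1 atm), Pd/C, EtOAc, 23 °C
Reagents that add atoms: none
Why: Hydrogenolysis of a benzyl ether; no alkene is left in the molecule and the dioxolane is stable under neutral conditions.

Step 13
Reactants: 21 primary alcohol
Product: 22 decalin aldehyde (C10 formyl on quaternary C12)
Conditions: Dess–Martin periodinane, NaHCO3, CH2Cl2, 0 → 23 °C
Reagents that add atoms: none
Why: Dess–Martin oxidation of a neopentyl primary alcohol; the aldehyde has no α-hydrogen and cannot epimerize.

Step 14
Reactants: 23 (R)-4-[(tert-butyldimethylsilyl)oxy]cyclopent-2-en-1-one
Product: 24 (3R,4R)-4-[(tert-butyldimethylsilyl)oxy]-3-methyl-1-[(trimethylsilyl)oxy]cyclopent-1-ene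
Conditions: Me2CuLi (from MeLi and CuI), TMSCl, THF, −78 °C; Et3N, non-aqueous work-up
Reagents that add atoms: lithium dimethylcuprate, [Li+].C[Cu-]C; chlorotrimethylsilane, C[Si](C)(C)Cl
Why: Cuprate conjugate addition to a 4-silyloxycyclopentenone occurs anti to the silyloxy group (sets C7 trans to C5–O), and the regiodefined enolate is trapped as its silyl enol ether.

Step 15
Reactants: 24 (3R,4R)-4-[(tert-butyldimethylsilyl)oxy]-3-methyl-1-[(trimethylsilyl)oxy]cyclopent-1-ene
Product: 25 (R)-4-[(tert-butyldimethylsilyl)oxy]-3-methylcyclopent-2-en-1-one
Conditions: Pd(OAc)2, MeCN, 23 °C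
Reagents that add atoms: none
Why: Saegusa–Ito oxidation: the palladium enolate of divalent palladium loses the C7 hydrogen by β-hydride elimination, restoring the enone now carrying the methyl group; the C5 stereocentre is not touched.

Step 16
Reactants: 25 (R)-4-[(tert-butyldimethylsilyl)oxy]-3-methylcyclopent-2-en-1-one
Product: 27 (R)-2-bromo-4-[(tert-butyldimethylsilyl)oxy]-3-methylcyclopent-2-en-1-one, via dibromo ketone 26 (not isolated)
Conditions: Br2, CH2Cl2, 0 °C; then Et3N, 0 → 23 °C
Reagents that add atoms: bromine, BrBr
Why: Bromine addition to the enone followed by dehydrobromination with amine base is the standard route to α-bromo enones; the base also scavenges HBr and protects the silyl ether.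

Step 17
Reactants: 27 (R)-2-bromo-4-[(tert-butyldimethylsilyl)oxy]-3-methylcyclopent-2-en-1-one
Product: 28 (R)-6-bromo-8-[(tert-butyldimethylsilyl)oxy]-7-methyl-1,4-dioxaspiro[4.4]non-6-ene
Conditions: (TMSOCH2)2, TMSOTf (cat.), CH2Cl2, −78 → −20 °C
Reagents that add atoms: 1,2-bis(trimethylsilyloxy)ethane, C[Si](C)(C)OCCO[Si](C)(C)C
Why: Aprotic ketalization with the bis-silyl ether of ethylene glycol spares the allylic silyl ether and leaves the alkene in place; the ketal turns the bromo enone into a precursor of an α-keto vinyl anion equivalent.

Step 18
Reactants: 28 (R)-6-bromo-8-[(tert-butyldimethylsilyl)oxy]-7-methyl-1,4-dioxaspiro[4.4]non-6-ene; 22 decalin aldehyde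
Product: 30 coupled allylic carbinol (C9–C10 bond formed; C10 epimers), via vinyllithium 29 (not isolated)
Conditions: t-BuLi (2 equiv), THF, −78 °C; then 22, −78 → −40 °C
Reagents that add atoms: none
Why: Bromine–lithium exchange gives the vinyllithium, which adds to the non-enolizable aldehyde; the C10 configuration is not relied on here because it is reset in steps 19 and 20.

Step 19
Reactants: 30 coupled allylic carbinol
Product: 31 C10 ketone (enone C10(=O)–C9=C7)
Conditions: Dess–Martin periodinane, NaHCO3, CH2Cl2, 0 → 23 °C
Reagents that add atoms: none
Why: Dess–Martin oxidation of a hindered allylic alcohol under buffered conditions that leave both ketals and the silyl ether intact.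

Step 20
Reactants: 31 C10 ketone
Product: 32 allylic alcohol with the C10 configuration of the target (C5 silyl ether; both ketals in place)
Conditions: LiAlH4, Et2O, −78 °C
Reagents that add atoms: none
Why: 1,2-Reduction under Felkin–Anh control: hydride attacks anti to the C12–C25 bond and passes over the small C13 methyl, which gives the target configuration at C10; the β-carbon is fully substituted, so conjugate reduction does not compete.

Step 21
Reactants: 32 allylic alcohol with the C10 configuration of the target
Product: 33 cyclopentene diol (free C5–OH and C10–OH; C7=C9; both ketals in place)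
Conditions: Bu4NF, THF, 0 → 23 °C
Reagents that add atoms: none
Why: Fluoride cleavage of the secondary silyl ether frees the C5 hydroxyl, which is needed as a directing group and would otherwise block the face to be hydrogenated.

Step 22
Reactants: 33 cyclopentene diol
Product: 34 saturated diol (C7–H and C9–H cis to the C5–OH; C7 methyl trans to C5–OH and cis to the C9–C10 bond)
Conditions: H2 (1–5 atm), [Ir(cod)(PCy3)(py)]PF6 (20 mol %), CH2Cl2, 23 °C
Reagents that add atoms: none
Why: Hydroxyl-directed hydrogenation with a cationic iridium catalyst, which reduces tetrasubstituted alkenes; the allylic C5–OH delivers H2 to its own face, and the C10–OH, in the conformer that minimizes A(1,3) strain (C10–H eclipsing the C7 methyl side), directs to the same face, so syn addition sets C7 and C9 as in the target.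

Step 23
Reactants: 34 saturated diol
Product: 35 bis(tert-butyldimethylsilyl) ether of 34
Conditions: TBSOTf, 2,6-lutidine, CH2Cl2, −78 → 23 °C
Reagents that add atoms: tert-butyldimethylsilyl triflate, CC(C)(C)[Si](C)(C)OS(=O)(=O)C(F)(F)F
Why: The silyl triflate silylates even the hindered C10 carbinol; protection keeps the future β-hydroxy ketone from retro-aldol cleavage and the hydroxyls from the titanium reagent.

Step 24
Reactants: 35 bis(tert-butyldimethylsilyl) ether of 34
Product: 36 diketone (C3 cyclopentanone and C2 methyl ketone; C5 and C10 silyl ethers)
Conditions: PPTS, acetone/H2O (10:1), 50 °C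
Reagents that add atoms: water, O
Why: Mild acid-catalysed hydrolysis of the two dioxolanes; a weakly acidic pyridinium salt is chosen so that the secondary silyl ethers survive and enolization of the C3 ketone toward C9 stays slow.

Step 25
Reactants: 36 diketone
Product: 37 tetracyclic bis(silyl ether) (rings A to D; C2=C3)
Conditions: TiCl3(DME)1.5, Zn–Cu couple, DME, reflux; slow addition of 36 by syringe pump
Reagents that add atoms: none
Why: Intramolecular McMurry coupling: low-valent titanium joins the two ketyl carbons to a titanium pinacolate and deoxygenates it to the tetrasubstituted alkene; the reaction is suited to medium rings and fully substituted alkenes, and the alkene geometry is fixed by the ring.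

Step 26
Reactants: 37 tetracyclic bis(silyl ether)
Product: 38 target diol (CNP0213887.1)
Conditions: Bu4NF, THF, 50 °C
Reagents that add atoms: none
Why: Fluoride-mediated desilylation avoids acid, which could move the tetrasubstituted alkene; no stereocentre is affected.

## Compound list

1 | ethyl 2-(2-methyl-1,3-dioxolan-2-yl)acetate | CCOC(=O)CC1(C)OCCO1 | starting material
2 | 2-(2-methyl-1,3-dioxolan-2-yl)acetaldehyde | O=CCC1(C)OCCO1 | intermediate
3 | 2-(triphenylphosphoranylidene)propanal | CC(C=O)=P(c1ccccc1)(c1ccccc1)c1ccccc1 | starting material
4 | (E)-2-methyl-4-(2-methyl-1,3-dioxolan-2-yl)but-2-enal | O=C/C(C)=C/CC1(C)OCCO1 | intermediate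
5 | isoprene | C=CC(C)=C | starting material
6 | (1R,6S)-1,4-dimethyl-6-[(2-methyl-1,3-dioxolan-2-yl)methyl]cyclohex-3-ene-1-carbaldehyde | O=C[C@]1(C)CC=C(C)C[C@H]1CC1(C)OCCO1 | intermediate
7 | (1R,6S)-1,4-dimethyl-6-(2-oxopropyl)cyclohex-3-ene-1-carbaldehyde | O=C[C@]1(C)CC=C(C)C[C@H]1CC(C)=O | intermediate (not isolated)
8 | trans-fused dienone of rings C and D (C12 ketone, C14=C15, C19=C20) | O=C1C=C[C@]2(C)CC=C(C)C[C@H]2C1 | intermediate
9 | 2-(2-bromoethyl)-2-methyl-1,3-dioxolane | BrCCC1(C)OCCO1 | starting material
10 | 2-(2-iodoethyl)-2-methyl-1,3-dioxolane | ICCC1(C)OCCO1 | intermediate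
11 | C25-alkylated dienone (C26 chain α, equatorial) | O=C1C=C[C@]2(C)CC=C(C)C[C@H]2[C@@H]1CCC1(C)OCCO1 | intermediate
12 | tributyl[(benzyloxy)methyl]stannane | CCCC[Sn](CCCC)(CCCC)COCc1ccccc1 | starting material
13 | (benzyloxymethyl)lithium | [Li]COCc1ccccc1 | intermediate (not isolated)
14 | tertiary allylic alcohol at C12 with CH2OBn (C12 epimers) | OC1(COCc2ccccc2)C=C[C@]2(C)CC=C(C)C[C@H]2[C@@H]1CCC1(C)OCCO1 | intermediate
15 | transposed enone (C15 ketone, C14=C12) | C(OCc1ccccc1)C1=CC(=O)[C@]2(C)CC=C(C)C[C@H]2[C@@H]1CCC1(C)OCCO1 | intermediate
16 | β-methyl ketone (C12 quaternary: methyl α, CH2OBn β) | C(OCc1ccccc1)[C@@]1(C)CC(=O)[C@]2(C)CC=C(C)C[C@H]2[C@@H]1CCC1(C)OCCO1 | intermediate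
17 | hydrazone of 16 | C(OCc1ccccc1)[C@@]1(C)CC(=NN)[C@]2(C)CC=C(C)C[C@H]2[C@@H]1CCC1(C)OCCO1 | intermediate (not isolated)
18 | deoxygenated benzyl ether (C19=C20) | C(OCc1ccccc1)[C@@]1(C)CC[C@]2(C)CC=C(C)C[C@H]2[C@@H]1CCC1(C)OCCO1 | intermediate
19 | N′-alkyl octylsulfonyl hydrazide at the new C20 methylene (C20 epimers) | C(OCc1ccccc1)[C@@]1(C)CC[C@]2(C)CCC(C)(CNNS(=O)(=O)CCCCCCCC)C[C@H]2[C@@H]1CCC1(C)OCCO1 | intermediate (not isolated)
20 | gem-dimethyl benzyl ether | C(OCc1ccccc1)[C@@]1(C)CC[C@]2(C)CCC(C)(C)C[C@H]2[C@@H]1CCC1(C)OCCO1 | intermediate
21 | primary alcohol (C10–OH) | OC[C@@]1(C)CC[C@]2(C)CCC(C)(C)C[C@H]2[C@@H]1CCC1(C)OCCO1 | intermediate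
22 | decalin aldehyde (C10 formyl) | O=C[C@@]1(C)CC[C@]2(C)CCC(C)(C)C[C@H]2[C@@H]1CCC1(C)OCCO1 | intermediate
23 | (R)-4-[(tert-butyldimethylsilyl)oxy]cyclopent-2-en-1-one | O=C1C=C[C@H](O[Si](C)(C)C(C)(C)C)C1 | starting material
24 | (3R,4R)-4-[(tert-butyldimethylsilyl)oxy]-3-methyl-1-[(trimethylsilyl)oxy]cyclopent-1-ene | C[C@@H]1C=C(O[Si](C)(C)C)C[C@H]1O[Si](C)(C)C(C)(C)C | intermediate
25 | (R)-4-[(tert-butyldimethylsilyl)oxy]-3-methylcyclopent-2-en-1-one | CC1=CC(=O)C[C@H]1O[Si](C)(C)C(C)(C)C | intermediate
26 | 2,3-dibromo ketone from 25 (mixture at the two new centres) | CC1(Br)C(Br)C(=O)C[C@H]1O[Si](C)(C)C(C)(C)C | intermediate (not isolated)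
27 | (R)-2-bromo-4-[(tert-butyldimethylsilyl)oxy]-3-methylcyclopent-2-en-1-one | CC1=C(Br)C(=O)C[C@H]1O[Si](C)(C)C(C)(C)C | intermediate
28 | (R)-6-bromo-8-[(tert-butyldimethylsilyl)oxy]-7-methyl-1,4-dioxaspiro[4.4]non-6-ene | CC1=C(Br)C2(OCCO2)C[C@H]1O[Si](C)(C)C(C)(C)C | intermediate
29 | vinyllithium from 28 | CC1=C([Li])C2(OCCO2)C[C@H]1O[Si](C)(C)C(C)(C)C | intermediate (not isolated)
30 | coupled allylic carbinol (C10 epimers) | OC(C1=C(C)[C@H](O[Si](C)(C)C(C)(C)C)CC12OCCO2)[C@@]1(C)CC[C@]2(C)CCC(C)(C)C[C@H]2[C@@H]1CCC1(C)OCCO1 | intermediate
31 | C10 ketone | O=C(C1=C(C)[C@H](O[Si](C)(C)C(C)(C)C)CC12OCCO2)[C@@]1(C)CC[C@]2(C)CCC(C)(C)C[C@H]2[C@@H]1CCC1(C)OCCO1 | intermediate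
32 | allylic alcohol, C10 as in the target | O[C@H](C1=C(C)[C@H](O[Si](C)(C)C(C)(C)C)CC12OCCO2)[C@@]1(C)CC[C@]2(C)CCC(C)(C)C[C@H]2[C@@H]1CCC1(C)OCCO1 | intermediate
33 | cyclopentene diol | O[C@H](C1=C(C)[C@H](O)CC12OCCO2)[C@@]1(C)CC[C@]2(C)CCC(C)(C)C[C@H]2[C@@H]1CCC1(C)OCCO1 | intermediate
34 | saturated diol (C5, C7, C9, C10 as in the target) | O[C@H]([C@H]1[C@@H](C)[C@H](O)CC12OCCO2)[C@@]1(C)CC[C@]2(C)CCC(C)(C)C[C@H]2[C@@H]1CCC1(C)OCCO1 | intermediate
35 | bis(tert-butyldimethylsilyl) ether of 34 | CC(C)(C)[Si](C)(C)O[C@H]([C@H]1[C@@H](C)[C@H](O[Si](C)(C)C(C)(C)C)CC12OCCO2)[C@@]1(C)CC[C@]2(C)CCC(C)(C)C[C@H]2[C@@H]1CCC1(C)OCCO1 | intermediate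
36 | diketone (C3 and C2 ketones, bis-silyl ether) | CC(C)(C)[Si](C)(C)O[C@H]([C@H]1[C@@H](C)[C@H](O[Si](C)(C)C(C)(C)C)CC1=O)[C@@]1(C)CC[C@]2(C)CCC(C)(C)C[C@H]2[C@@H]1CCC(C)=O | intermediate
37 | tetracyclic bis(silyl ether) | C/C1=C2\C[C@@H](O[Si](C)(C)C(C)(C)C)[C@H](C)[C@@H]2[C@@H](O[Si](C)(C)C(C)(C)C)[C@@]2(C)CC[C@]3(C)CCC(C)(C)C[C@H]3[C@@H]2CC1 | intermediate
38 | CNP0213887.1 | C/C1=C2\C[C@@H](O)[C@H](C)[C@@H]2[C@@H](O)[C@@]2(C)CC[C@]3(C)CCC(C)(C)C[C@H]3[C@@H]2CC1 | target

## Step count and least certain steps

Total step count: 26 (steps 1–13 decalin aldehyde, step 5 being the side-chain iodide; steps 14–17 ring A bromide; steps 18–26 end game). Longest linear sequence: 21 steps (1–4, 6–13, 18–26).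

**Step 3 (key step).** The likely failure is slow cycloaddition of a trisubstituted enal with an unactivated diene, made worse by binding of the boron acid to the dioxolane oxygens and by acid-induced opening of the ketal; the result would be low conversion and eroded enantioselectivity. The fallback gives up catalytic induction for resolution. It sets out from 4 and 5: cycloaddition promoted by Me2AlCl in CH2Cl2 at −40 °C (or thermally in a sealed tube) should give 6 together with its enantiomer ent-6 F1; step 4 on this mixture gives 8 together with ent-8 F2; and 8 is separated from F2 by preparative chromatography on a chiral stationary phase. The route is rejoined at 8.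

**Step 11.** The tertiary C20 radical may be reduced by a second hydrogen-atom transfer before it is trapped, or its capture by the hydrazone may be slow at this hindered centre. The fallback uses two classical operations and sets out from 18: Simmons–Smith cyclopropanation (Et2Zn, CH2I2, CF3CO2H, CH2Cl2) gives cyclopropane F3, and hydrogenolysis of the least hindered cyclopropane bond (H2, PtO2, acetic acid buffered with NaOAc) opens it to the gem-dimethyl group. The route is rejoined at 20; if the dioxolane is partly lost, it is re-installed with ethylene glycol before step 12.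

**Step 20.** Facial discrimination at the hindered C10 ketone, which is twisted out of conjugation, may be poor, or the sense may be opposite to the model. The fallback needs no new compound (F0): the addition in step 18 follows the complementary trajectory, so the epimer of 30 that is identical with 32 is separated by chromatography of 30 and carried into step 21. The other epimer is recycled through 31 with an oxazaborolidine–borane (CBS) reduction under reagent control.

**Step 22.** The catalyst may be deactivated before it turns over on an alkene flanked by a spiro ketal, a quaternary-substituted carbinol and a methyl group, or delivery may be incomplete. The fallback changes the substrate class and the order of events and sets out from 33. Hydrolysis of both ketals (PPTS, acetone/H2O) gives enone diol diketone F4, whose alkene is now a less shielded 2,3-disubstituted cyclopentenone. Syn-hydrogenation (H2, Pd/C, EtOAc, the hydroxyls anchoring the substrate to the catalyst face) gives diol diketone F5. Silylation as in step 23 rejoins the route at 36. In this fallback the C9 centre is exposed as an α-keto stereocentre for one step longer.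

**Step 25.** The C3 ketone may enolize in the hot, Lewis-acidic slurry, which would epimerize C9 or eliminate the C5 silyloxy group; the coupling may also stall at the pinacol stage or turn intermolecular. The fallback separates C–C bond formation from deoxygenation and sets out from 36. SmI2 (divalent samarium, THF/HMPA, 23 °C) closes the ring by pinacol coupling to cis-diol F6. Thiocarbonyldiimidazole converts it into thionocarbonate F7. Corey–Winter olefination with 1,3-dimethyl-2-phenyl-1,3,2-diazaphospholidine at 40 °C gives 37, where the route is rejoined.

## Further compounds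

F1 | step 3 | ent-6, (1S,6R)-1,4-dimethyl-6-[(2-methyl-1,3-dioxolan-2-yl)methyl]cyclohex-3-ene-1-carbaldehyde | O=C[C@@]1(C)CC=C(C)C[C@@H]1CC1(C)OCCO1
F2 | step 3 | ent-8, enantiomer of the trans-fused dienone | O=C1C=C[C@@]2(C)CC=C(C)C[C@@H]2C1
F3 | step 11 | C19–C20 cyclopropane of 18 (either face) | C(OCc1ccccc1)[C@@]1(C)CC[C@]2(C)CC3CC3(C)C[C@H]2[C@@H]1CCC1(C)OCCO1
F0 | step 20 | none | none
F4 | step 22 | enone diol diketone (C3 enone, C2 ketone, free C5 and C10 hydroxyls) | O[C@H](C1=C(C)[C@H](O)CC1=O)[C@@]1(C)CC[C@]2(C)CCC(C)(C)C[C@H]2[C@@H]1CCC(C)=O
F5 | step 22 | diol diketone (C7 and C9 as in the target) | O[C@H]([C@H]1[C@@H](C)[C@H](O)CC1=O)[C@@]1(C)CC[C@]2(C)CCC(C)(C)C[C@H]2[C@@H]1CCC(C)=O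
F6 | step 25 | tetracyclic C2,C3 cis-diol, bis-silyl ether | CC1(O)C2(O)C[C@@H](O[Si](C)(C)C(C)(C)C)[C@H](C)[C@@H]2[C@@H](O[Si](C)(C)C(C)(C)C)[C@@]2(C)CC[C@]3(C)CCC(C)(C)C[C@H]3[C@@H]2CC1
F7 | step 25 | cyclic thionocarbonate of F6 | CC12OC(=S)OC13C[C@@H](O[Si](C)(C)C(C)(C)C)[C@H](C)[C@@H]3[C@@H](O[Si](C)(C)C(C)(C)C)[C@@]3(C)CC[C@]4(C)CCC(C)(C)C[C@H]4[C@@H]3CC2
A1 | alternative 1 | tetracyclic bis-silyl ether with the C26 bis(phenylsulfonyl) group | C/C1=C2\C[C@@H](O[Si](C)(C)C(C)(C)C)[C@H](C)[C@@H]2[C@@H](O[Si](C)(C)C(C)(C)C)[C@@]2(C)CC[C@]3(C)CCC(C)(C)C[C@H]3[C@@H]2C(S(=O)(=O)c4ccccc4)(S(=O)(=O)c5ccccc5)C1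
A2 | alternative 2 | tetracyclic C10 ketone, C5 benzyl ether (C5 epimer) | C/C1=C2\C[C@H](OCc4ccccc4)[C@H](C)[C@@H]2C(=O)[C@@]2(C)CC[C@]3(C)CCC(C)(C)C[C@H]3[C@@H]2CC1
A3 | alternative 3 | trans-decalin with C10 dimethyl acetal and C25 vinyl group | COC(OC)[C@@]2(C)CC[C@]3(C)CCC(C)(C)C[C@H]3[C@@H]2C=C
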